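This closed, stirred vessel takes free monomer, initiator and transfer agent, and we run it at two monomer charges.

| setting | dawn | winter |
|---|---|---|
| free monomer | 3.0 M | 0.80 M |
| transfer agent | 0.0300 M | 0.0300 M |
| initiator | 30 mM | 30 mM |
| time | 6.0 h | 6.0 h |

    free monomer + initiator → living end + monomer in chains (k1 = 0.0048 /M/min)
    2 free monomer → homo dimer (k2 = 3.4 × 10⁻⁷ /M/min)
    living end → dead end (k3 = 0.0026 /min)
    free monomer + living end → monomer in chains + living end, rate k4*[living end]*[free monomer] (k4 = 0.051 /M/min)
    living end + transfer agent → dead chain (k5 = 0.0084 /M/min)

- percentages count the free monomer that a species holds: one homo dimer counts as two
- two of one species on the left: rate k times its square, two consumed each time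
- the average divides the monomer in chains by the number of chains begun, living and dead together
- run time (dawn): 6.0 h

- which of the two ends with the longer chains by the average number of monomer units in a chain (chains begun, living or dead) ("neither" if they lie within 10%) (dawn / winter / neither)
- average number of monomer units in a chain (chains begun, living or dead) at the end, dawn
- average number of monomer units in a chain (chains begun, living or dead) at the end, winter

**The fork.** We follow one living end at dawn. It adds free monomer at 0.153 /min and dies, alone or on transfer agent, at 0.002852 /min. The ratio is 53.6. This is the reach, the units a living end adds in one mean life at the charged [free monomer] and [transfer agent]; the usual term is kinetic chain length. In winter the reach is 14.3.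

**First doubt.** Is the reach the average? No. A mean life is 5.84 h and the run is 6.0 h, so the run lasts about one life, and late chains are cut off. At constant [free monomer], a chain with a window left gets one minus exp(−window/life) of its reach. At dawn initiator waits 1.16 h on average, which gives a share of 0.563. In winter the wait is 4.34 h, longer than mid-run, so starts spread over the run. We take mid-run as the average start, and the share is 0.402.

**Second doubt.** Free monomer falls, and the reach falls with it. At dawn this share has the chains take 30.2% of the charge by our estimate, and we lower the mean level by half of that. The first unit of each chain also counts. The dawn share becomes 0.497. The winter share, with the first unit, is 0.471, before a smaller fall. We commit to half the reach: 26.8 at dawn and 7.15 in winter.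

**The forecast.** It names dawn for the longer chains, with 26.5 units at dawn and 6.8 in winter, reasoning that “the average is monomer consumed per initiator consumed”. Its winter figure lies below ours.

**The result.** The simulation gives the longer chains at dawn, with 26.6 units at dawn and 6.78 in winter. These are 0.496 of the dawn reach and 0.474 of the winter reach.

**Richer winter.** A winter flask charged with 1.4 M of free monomer, other charges and time held, has the same death rate at its charged [transfer agent]. Its reach is therefore 25.0, and half of that is 12.5. The simulation gives 11.8, which is 0.469 of the reach, with 11% of its initiator and 77.7% of its free monomer left.

The rate constants were set for the occasion; the result is computed.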